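Follow Xc, the catalyst that turns Xa into Xp, through these closed, stirred flasks, and ask how often each Xc charged has turned.

| flask | Xa | Xc | time |
|---|---|---|---|
| maple | 0.500 M | 0.00500 M |  |
| oak | 0.500 M | 0.00750 M |  |
| cedar | 1.50 M | 0.00500 M |  |
| elm | 0.500 M | 0.00500 M | 28 min |

| maple run: time / min | maple run: [Xp] / M | oak run: time / min | oak run: [Xp] / M | cedar run: time / min | cedar run: [Xp] / M |
|---|---|---|---|---|---|
| 0.44 | 0.0450 | 0.44 | 0.0585 | 0.44 | 0.1169 |
| 0.70 | 0.0652 | 0.70 | 0.0916 | 0.70 | 0.1785 |
| 1.1 | 0.0960 | 1.1 | 0.1198 | 1.1 | 0.2663 |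
| 1.7 | 0.1315 | 1.7 | 0.1593 | 1.7 | 0.3711 |
| 2.8 | 0.1762 | 2.8 | 0.2127 | 2.8 | 0.5287 |
| 4.4 | 0.2248 | 4.4 | 0.2631 | 4.4 | 0.6843 |
| 6.9 | 0.2746 | 6.9 | 0.3147 | 6.9 | 0.8456 |
| 11 | 0.3195 | 11 | 0.3546 | 11 | 0.9994 |

(standard deviation of a reading: 0.002 M)

- Overall: Xa -> Xp, with Xc as catalyst.
- Constant volume, constant temperature.
- Bound and free are read together.
- An order is taken over about fifteen percent of the charge, up and down.

- reaction order in [Xa] at the outset, round the charge of the maple run, defined at two percent of the Xa turned into Xp (one fixed amount of Xp, the same in the runs compared)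
- reaction order in [Xc] at the outset, round the charge of the maple run, defined at two percent of the Xa turned into Xp
- Xp in the elm run at 28 min, as a share of the Xa charged

Count turnovers first: in the maple run, 0.0450 M of Xp after 0.44 min on 0.00500 M of Xc reads as 20.5 min⁻¹, and this is the number to carry, the turnover rate (turnover frequency), meaning the Xp made per minute per Xc charged, bound and free together, whose inverse is the time of one turn of the catalyst. Read the same way, the first reading of the oak run gives 17.7 min⁻¹, lower than in the maple run, so my own reckoning puts the order in Xc near 0.647. The cedar run gives 53.1 min⁻¹, so my mean order in Xa between 0.500 M and 1.50 M is 0.866, but that spans a wide step, and no two runs here sit close enough to read the narrow-band order directly. The elm run repeats the maple charge, which allows 100 turnovers, and the maple run has made 63.9 of them by 11 min.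

The forecast sets the order in Xa at 0.9 (0.78 to 1), the order in Xc at 0.8 (0.6 to 1) and the elm run at 78% (72% to 84%), and says of the catalyst: “Free and bound catalyst may be partly tied up.”

The flask gives an order in Xa of 1.4, an order in Xc of 0.81, and 80.4% in the elm run at 28 min, which is 80.4 turnovers.

    Xc + Xa ⇌ Xc.Xa, settled at all times (1.190 M⁻¹)
    Xc.Xa + Xa ⇌ Xc.Xa2, settled at all times (3.430 M⁻¹)
    Xc.Xa2 → Xp + Xc.Xa (76.80 min⁻¹)
    Xc + Xp ⇌ Xc.Xp, settled at all times (11.40 M⁻¹)
    2 Xc ⇌ Xc2, settled at all times (262.0 M⁻¹)

Now apply the turnover rate at equal Xp, where two percent of the Xa of the maple run has turned: the maple run gives 21.7 min⁻¹, and the oak run gives 19.9 min⁻¹, lower than in the maple run. The pairing of two Xc to Xc2 is the reason, for the order in Xc is 0.81 with that pairing and 0.99 in the same run with the pairing taken away. The cedar run's rate ratio of 2.6 still means a mean order of 0.882 across the wide step, while round the maple charge the order in Xa is 1.4 with that pairing and 1.1 in the same run with the pairing taken away.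

The data come from a simulation for an exercise; the scatter is artificial.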